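**Retrosynthetic overview**

1. The target comes from 2-methoxy-4-(3,5,7-trihydroxy-4-oxo-4H-chromen-2-yl)phenyl pivalate 19 by sulfation of O3 and O7 and removal of the pivalate; 19 comes from chromone 18 by BCl3 cleavage of the chelated 5-O-ethyl and 3-O-MOM ethers.
2. Feature used: ring A carries a sulfated oxygen on C7 and a free hydroxyl on C5. Disconnecting C6–C7 (and C8–C8a through a Wolff shift) lets C7 come from a ketene carbon (free phenol) and C5 from an enol-ether carbon (ether), so the two oxygens are formed already differentiated.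
3. Ring A is therefore closed last on a fully substituted monocyclic 4-pyranone (ring C): diazoketone 15 → ketene → six-electron electrocyclisation → 18.
4. 15 derives from kojic acid, which supplies ring C with O3, the C4 carbonyl and the future C7 carbon: C6 iodination, O-MOM protection, C3 bromination, Suzuki coupling for ring B, oxidation of CH2OH, Stille coupling for the 1-ethoxyvinyl group, diazoketone formation.
5. Ring order: ring C (bought), ring B (attached preformed), ring A (built).

Key step: step 11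

Assumption: the sulfate monoesters 20 and 21 are written and counted as the free acids of the target SMILES; they would be handled as triethylammonium or potassium salts and passed through an acid-form cation-exchange resin only at the very end.

**Route**

Step 1
Reactants: 1 kojic acid [5-hydroxy-2-(hydroxymethyl)-4H-pyran-4-one]
Product: 2 3-hydroxy-6-(hydroxymethyl)-2-iodo-4H-pyran-4-one
Conditions: NIS (1.05 equiv), DMF, 0 °C to rt, dark
Reagents that add atoms: N-iodosuccinimide, O=C1CCC(=O)N1I
Why: electrophilic iodination of the enolic hydroxypyranone should go to the only carbon ortho to the free hydroxyl (kojic acid C6), the position at which kojic acid is known to take up halogens and other electrophiles.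

Step 2
Reactants: 2 3-hydroxy-6-(hydroxymethyl)-2-iodo-4H-pyran-4-one
Product: 3 6-(hydroxymethyl)-2-iodo-3-(methoxymethoxy)-4H-pyran-4-one
Conditions: MOMCl (1.05 equiv), K2CO3, acetone, 0 °C to rt
Reagents that add atoms: chloromethyl methyl ether, COCCl
Why: Williamson-type O-alkylation in which carbonate deprotonates only the acidic enolic hydroxyl, so the primary alcohol should stay free, as in the selective O-benzylation of kojic acid.

Step 3
Reactants: 3 6-(hydroxymethyl)-2-iodo-3-(methoxymethoxy)-4H-pyran-4-one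
Product: 4 3-bromo-2-(hydroxymethyl)-6-iodo-5-(methoxymethoxy)-4H-pyran-4-one
Conditions: NBS (1.1 equiv), MeCN, rt to 40 °C, dark
Reagents that add atoms: N-bromosuccinimide, O=C1CCC(=O)N1Br
Why: electrophilic alpha-bromination of a 4-pyranone (a vinylogous ester) at the one remaining ring C–H, alpha to the carbonyl and beta to the ring oxygen; it is placed before the arylation so that no electron-rich arene can compete for bromine.

Step 4
Reactants: 5 2-methoxy-4-(4,4,5,5-tetramethyl-1,3,2-dioxaborolan-2-yl)phenol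
Product: 6 2-methoxy-4-(4,4,5,5-tetramethyl-1,3,2-dioxaborolan-2-yl)phenyl 2,2-dimethylpropanoate
Conditions: PivCl (1.2 equiv), Et3N, DMAP (cat.), CH2Cl2, 0 °C to rt
Reagents that add atoms: pivaloyl chloride, CC(C)(C)C(=O)Cl
Why: DMAP-catalysed O-acylation of the phenol; a hindered aryl ester is chosen for O4' because it should survive mild aqueous base and BCl3, which an aryl benzyl ether would not, and can still be removed with base after sulfation.

Step 5
Reactants: 4 3-bromo-2-(hydroxymethyl)-6-iodo-5-(methoxymethoxy)-4H-pyran-4-one; 6 2-methoxy-4-(4,4,5,5-tetramethyl-1,3,2-dioxaborolan-2-yl)phenyl 2,2-dimethylpropanoate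
Product: 7 4-[5-bromo-6-(hydroxymethyl)-3-(methoxymethoxy)-4-oxo-4H-pyran-2-yl]-2-methoxyphenyl 2,2-dimethylpropanoate
Conditions: Pd(dppf)Cl2 (5 mol %), K3PO4 (2 equiv), 1,4-dioxane/H2O (10:1), 50 °C
Reagents that add atoms: none
Why: Suzuki–Miyaura coupling in which oxidative addition to zerovalent palladium should occur only at the C–I bond, which is both the weaker carbon–halogen bond and the vinylogous acyl halide position beta to the carbonyl, leaving the alpha C–Br bond for step 8.

Step 6
Reactants: 7 4-[5-bromo-6-(hydroxymethyl)-3-(methoxymethoxy)-4-oxo-4H-pyran-2-yl]-2-methoxyphenyl 2,2-dimethylpropanoate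
Product: 8 3-bromo-6-[4-(2,2-dimethylpropanoyloxy)-3-methoxyphenyl]-5-(methoxymethoxy)-4-oxo-4H-pyran-2-carboxylic acid
Conditions: TEMPO (0.2 equiv), PhI(OAc)2 (2.5 equiv), MeCN/H2O (1:1), rt
Reagents that add atoms: water, O
Why: oxoammonium (TEMPO) oxidation of the primary alcohol through the aldehyde hydrate to the acid, the same change that turns O-protected kojic acids into comenic acids; the medium is only as acidic as acetic acid, so the MOM ether and the pivalate should persist.

Step 7
Reactants: 8 3-bromo-6-[4-(2,2-dimethylpropanoyloxy)-3-methoxyphenyl]-5-(methoxymethoxy)-4-oxo-4H-pyran-2-carboxylic acid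
Product: 9 methyl 3-bromo-6-[4-(2,2-dimethylpropanoyloxy)-3-methoxyphenyl]-5-(methoxymethoxy)-4-oxo-4H-pyran-2-carboxylate
Conditions: MeI (1.5 equiv), KHCO3, DMF, rt
Reagents that add atoms: iodomethane, CI
Why: SN2 O-methylation of the carboxylate; the acid is masked so that the acid-labile enol ether installed next never sits beside a free carboxylic acid, which would add to it to give a cyclic pseudo-ester.

Step 8
Reactants: 9 methyl 3-bromo-6-[4-(2,2-dimethylpropanoyloxy)-3-methoxyphenyl]-5-(methoxymethoxy)-4-oxo-4H-pyran-2-carboxylate; 10 tributyl(1-ethoxyvinyl)stannane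
Product: 11 methyl 6-[4-(2,2-dimethylpropanoyloxy)-3-methoxyphenyl]-3-(1-ethoxyethenyl)-5-(methoxymethoxy)-4-oxo-4H-pyran-2-carboxylate
Conditions: Pd(PPh3)2Cl2 (5 mol %), toluene, 95 °C, Ar; aq. KF work-up, Et3N-deactivated silica
Reagents that add atoms: none
Why: Stille coupling of an electron-poor alpha-bromoenone, as practised on 3-bromochromones, with the alpha-alkoxyvinylstannane; the neutral medium and base-washed silica should keep the enol ether unhydrolysed.

Step 9
Reactants: 11 methyl 6-[4-(2,2-dimethylpropanoyloxy)-3-methoxyphenyl]-3-(1-ethoxyethenyl)-5-(methoxymethoxy)-4-oxo-4H-pyran-2-carboxylate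
Product: 12 lithium 6-[4-(2,2-dimethylpropanoyloxy)-3-methoxyphenyl]-3-(1-ethoxyethenyl)-5-(methoxymethoxy)-4-oxo-4H-pyran-2-carboxylate
Conditions: LiOH·H2O (1.05 equiv), THF/H2O (3:1), 0 °C; lyophilise, toluene azeotrope
Reagents that add atoms: lithium hydroxide, [Li+].[OH-]
Why: saponification in which the methyl ester on the electron-poor pyranone carbon should be far more electrophilic than the hindered aryl pivalate; isolating the lithium salt avoids ever protonating the acid next to the enol ether.

Step 10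
Reactants: 12 lithium 6-[4-(2,2-dimethylpropanoyloxy)-3-methoxyphenyl]-3-(1-ethoxyethenyl)-5-(methoxymethoxy)-4-oxo-4H-pyran-2-carboxylate; 13 (trimethylsilyl)diazomethane
Product: 15 4-[6-(2-diazoacetyl)-5-(1-ethoxyethenyl)-3-(methoxymethoxy)-4-oxo-4H-pyran-2-yl]-2-methoxyphenyl 2,2-dimethylpropanoate, via isobutyl mixed carbonic anhydride 14 (not isolated)
Conditions: i-BuOCOCl (1.1 equiv), THF, −15 °C; then TMSCHN2 (2.5 equiv), MeCN, 0 °C to rt, dark; aq. NaHCO3
Reagents that add atoms: none
Why: C-acylation of the diazoalkane by the mixed carbonic anhydride made from the carboxylate salt and isobutyl chloroformate (the first half of an Arndt–Eistert sequence), the silyl group being lost on work-up; no acid is generated, so the enol ether should survive, and the diazoketone is kept cold and dark and used at once.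

Step 11
Reactants: 15 4-[6-(2-diazoacetyl)-5-(1-ethoxyethenyl)-3-(methoxymethoxy)-4-oxo-4H-pyran-2-yl]-2-methoxyphenyl 2,2-dimethylpropanoate
Product: 18 4-[5-ethoxy-7-hydroxy-3-(methoxymethoxy)-4-oxo-4H-chromen-2-yl]-2-methoxyphenyl 2,2-dimethylpropanoate, via pyranonylketene 16 (not isolated), via cyclohexa-2,4-dienone 17 (not isolated)
Conditions: hν (blue LED, ca. 440 nm), degassed anhydrous toluene (0.005 M), 20 °C, Ar
Reagents that add atoms: none
Why: Proposed new method: absorption by the diazo chromophore expels N2 with a concerted 1,2-shift of the pyranonyl group from the acyl carbon to the diazo carbon (Wolff rearrangement, creating the C8–C8a bond), so that ketene 16 forms, in which the ketene C=C, the pyranone C5=C6 bond (the future C4a=C8a) and the 1-ethoxyvinyl group make up a 1,3,5-hexatriene. This triene should close ring A by a thermal six-electron disrotatory electrocyclisation that joins the vinyl CH2 (C6) to the ketene carbon (C7), after which dienone 17 enolises to the phenol. The closest known reaction is the photo-Wolff rearrangement of ortho-alkenyl aroyl diazomethanes with electrocyclisation of the resulting dienylketenes to naphthols; a 4-pyranone as the migrating group and as the central double bond has not been shown. No stereocenter is formed. The step needs electrocyclisation to outrun carbene cyclopropanation of the enol ether, ketene dimerisation or (2+2) addition, and acylation of the product phenol; this should be secured by the s-Z geometry of the diazoketone that favours the concerted shift, the fixed cis disposition of the two arms on the planar pyranone, the match of the nucleophilic enol-ether terminus with the electrophilic ketene carbon, high dilution in a nucleophile-free solvent and light absorbed only by the diazo group.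

Step 12
Reactants: 18 4-[5-ethoxy-7-hydroxy-3-(methoxymethoxy)-4-oxo-4H-chromen-2-yl]-2-methoxyphenyl 2,2-dimethylpropanoate
Product: 19 2-methoxy-4-(3,5,7-trihydroxy-4-oxo-4H-chromen-2-yl)phenyl 2,2-dimethylpropanoate
Conditions: BCl3 (1 M in CH2Cl2, 5 equiv), CH2Cl2, −78 °C to rt; then H2O
Reagents that add atoms: none
Why: Lewis-acid ether cleavage in which boron chelated between the C4 carbonyl and O5 (and O3) activates only the 5-O-ethyl and 3-O-MOM groups for chloride attack, the selectivity known for 5-alkoxyflavones, while the unchelated 3'-methyl ether and the pivalate should remain.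

Step 13
Reactants: 19 2-methoxy-4-(3,5,7-trihydroxy-4-oxo-4H-chromen-2-yl)phenyl 2,2-dimethylpropanoate
Product: 20 2-methoxy-4-[5-hydroxy-4-oxo-3,7-bis(sulfooxy)-4H-chromen-2-yl]phenyl 2,2-dimethylpropanoate
Conditions: SO3·NEt3 (8 equiv), Et3N, DMF, 50 °C; Sephadex LH-20 (MeOH)
Reagents that add atoms: sulfur trioxide–triethylamine complex, CC[N+](CC)(CC)S(=O)(=O)[O-]
Why: O-sulfation of hydroxyls with a sulfur trioxide–amine complex; the 5-hydroxyl, held in a hydrogen bond to the C4 carbonyl, is the one flavonol hydroxyl that resists these conditions, and O4' is blocked, so sulfation should stop at O3 and O7.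

Step 14
Reactants: 20 2-methoxy-4-[5-hydroxy-4-oxo-3,7-bis(sulfooxy)-4H-chromen-2-yl]phenyl 2,2-dimethylpropanoate
Product: 21 isorhamnetin 3,7-di-O-sulfate [2-(4-hydroxy-3-methoxyphenyl)-5-hydroxy-4-oxo-4H-chromene-3,7-diyl bis(hydrogen sulfate)]
Conditions: K2CO3 (3 equiv), MeOH, 0 °C to rt, Ar; then Dowex 50W (H+ form), H2O, 0 °C; lyophilise
Reagents that add atoms: none
Why: base-mediated methanolysis (transesterification) of the aryl ester, to which aryl sulfate monoester anions are inert; the acid form is generated cold on the resin and freeze-dried at once because the free sulfuric half-esters hydrolyse on standing.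

**Compound list**

1 | kojic acid, 5-hydroxy-2-(hydroxymethyl)-4H-pyran-4-one | O=c1cc(CO)occ1O | starting material
2 | 3-hydroxy-6-(hydroxymethyl)-2-iodo-4H-pyran-4-one | O=c1cc(CO)oc(I)c1O | intermediate
3 | 6-(hydroxymethyl)-2-iodo-3-(methoxymethoxy)-4H-pyran-4-one | O=c1cc(CO)oc(I)c1OCOC | intermediate
4 | 3-bromo-2-(hydroxymethyl)-6-iodo-5-(methoxymethoxy)-4H-pyran-4-one | O=c1c(Br)c(CO)oc(I)c1OCOC | intermediate
5 | 2-methoxy-4-(4,4,5,5-tetramethyl-1,3,2-dioxaborolan-2-yl)phenol | COc1cc(B2OC(C)(C)C(C)(C)O2)ccc1O | starting material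
6 | 2-methoxy-4-(4,4,5,5-tetramethyl-1,3,2-dioxaborolan-2-yl)phenyl 2,2-dimethylpropanoate | COc1cc(B2OC(C)(C)C(C)(C)O2)ccc1OC(=O)C(C)(C)C | intermediate
7 | 4-[5-bromo-6-(hydroxymethyl)-3-(methoxymethoxy)-4-oxo-4H-pyran-2-yl]-2-methoxyphenyl 2,2-dimethylpropanoate | O=c1c(Br)c(CO)oc(-c2ccc(OC(=O)C(C)(C)C)c(OC)c2)c1OCOC | intermediate
8 | 3-bromo-6-[4-(2,2-dimethylpropanoyloxy)-3-methoxyphenyl]-5-(methoxymethoxy)-4-oxo-4H-pyran-2-carboxylic acid | O=C(O)c1oc(-c2ccc(OC(=O)C(C)(C)C)c(OC)c2)c(OCOC)c(=O)c1Br | intermediate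
9 | methyl 3-bromo-6-[4-(2,2-dimethylpropanoyloxy)-3-methoxyphenyl]-5-(methoxymethoxy)-4-oxo-4H-pyran-2-carboxylate | COC(=O)c1oc(-c2ccc(OC(=O)C(C)(C)C)c(OC)c2)c(OCOC)c(=O)c1Br | intermediate
10 | tributyl(1-ethoxyvinyl)stannane | CCOC(=C)[Sn](CCCC)(CCCC)CCCC | starting material
11 | methyl 6-[4-(2,2-dimethylpropanoyloxy)-3-methoxyphenyl]-3-(1-ethoxyethenyl)-5-(methoxymethoxy)-4-oxo-4H-pyran-2-carboxylate | COC(=O)c1oc(-c2ccc(OC(=O)C(C)(C)C)c(OC)c2)c(OCOC)c(=O)c1C(=C)OCC | intermediate
12 | lithium 6-[4-(2,2-dimethylpropanoyloxy)-3-methoxyphenyl]-3-(1-ethoxyethenyl)-5-(methoxymethoxy)-4-oxo-4H-pyran-2-carboxylate | [Li+].[O-]C(=O)c1oc(-c2ccc(OC(=O)C(C)(C)C)c(OC)c2)c(OCOC)c(=O)c1C(=C)OCC | intermediate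
13 | (trimethylsilyl)diazomethane | C[Si](C)(C)C=[N+]=[N-] | starting material
14 | isobutyl mixed carbonic anhydride of the acid of 12 | CC(C)COC(=O)OC(=O)c1oc(-c2ccc(OC(=O)C(C)(C)C)c(OC)c2)c(OCOC)c(=O)c1C(=C)OCC | intermediate
15 | 4-[6-(2-diazoacetyl)-5-(1-ethoxyethenyl)-3-(methoxymethoxy)-4-oxo-4H-pyran-2-yl]-2-methoxyphenyl 2,2-dimethylpropanoate | [N-]=[N+]=CC(=O)c1oc(-c2ccc(OC(=O)C(C)(C)C)c(OC)c2)c(OCOC)c(=O)c1C(=C)OCC | intermediate
16 | 4-[5-(1-ethoxyethenyl)-3-(methoxymethoxy)-4-oxo-6-(2-oxoethenyl)-4H-pyran-2-yl]-2-methoxyphenyl 2,2-dimethylpropanoate (ketene) | O=C=Cc1oc(-c2ccc(OC(=O)C(C)(C)C)c(OC)c2)c(OCOC)c(=O)c1C(=C)OCC | intermediate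
17 | 4-[5-ethoxy-3-(methoxymethoxy)-4,7-dioxo-6,7-dihydro-4H-chromen-2-yl]-2-methoxyphenyl 2,2-dimethylpropanoate | CCOC1=C2C(=O)C(OCOC)=C(c3ccc(OC(=O)C(C)(C)C)c(OC)c3)OC2=CC(=O)C1 | intermediate
18 | 4-[5-ethoxy-7-hydroxy-3-(methoxymethoxy)-4-oxo-4H-chromen-2-yl]-2-methoxyphenyl 2,2-dimethylpropanoate | CCOc1cc(O)cc2oc(-c3ccc(OC(=O)C(C)(C)C)c(OC)c3)c(OCOC)c(=O)c12 | intermediate
19 | 2-methoxy-4-(3,5,7-trihydroxy-4-oxo-4H-chromen-2-yl)phenyl 2,2-dimethylpropanoate | COc1cc(-c2oc3cc(O)cc(O)c3c(=O)c2O)ccc1OC(=O)C(C)(C)C | intermediate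
20 | 2-methoxy-4-[5-hydroxy-4-oxo-3,7-bis(sulfooxy)-4H-chromen-2-yl]phenyl 2,2-dimethylpropanoate | COc1cc(-c2oc3cc(OS(=O)(=O)O)cc(O)c3c(=O)c2OS(=O)(=O)O)ccc1OC(=O)C(C)(C)C | intermediate
21 | isorhamnetin 3,7-di-O-sulfate | COc1cc(-c2oc3cc(OS(=O)(=O)O)cc(O)c3c(=O)c2OS(=O)(=O)O)ccc1O | target

**Totals and risks**

Total step count: 14. Longest linear sequence: 13 steps (kojic acid 1 to 21 through steps 1–3 and 5–14).

Steps most likely to fail:

1. Step 11 (proposed new method). The carbene may react before the 1,2-shift (cyclopropanation of the enol ether, insertion), or the ketene may be consumed by dimerisation, (2+2) addition or acylation of the phenol already formed instead of electrocyclising. The fallback sets out from 15 and closes ring A by enolate acylation instead. The Wolff rearrangement is run in methanol (PhCO2Ag cat., Et3N, MeOH/THF, rt, dark, or the same irradiation in MeOH; Arndt–Eistert homologation) so that the ketene is deliberately trapped as methyl 2-{6-[4-(2,2-dimethylpropanoyloxy)-3-methoxyphenyl]-3-(1-ethoxyethenyl)-5-(methoxymethoxy)-4-oxo-4H-pyran-2-yl}acetate F1. PPTS in acetone/H2O at rt should hydrolyse the enol ether to the methyl ketone, methyl 2-{3-acetyl-6-[4-(2,2-dimethylpropanoyloxy)-3-methoxyphenyl]-5-(methoxymethoxy)-4-oxo-4H-pyran-2-yl}acetate F2. KOtBu in THF at 0 °C should then effect the intramolecular Claisen condensation of the acetyl enolate onto the ester (C6–C7 bond) with aromatisation, as known for 2-acetylarylacetates, giving 4-[5,7-dihydroxy-3-(methoxymethoxy)-4-oxo-4H-chromen-2-yl]-2-methoxyphenyl 2,2-dimethylpropanoate F3. HCl in MeOH at 40 °C removes the MOM group and the route is rejoined at 19, step 12 being skipped.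

2. Step 3. The pyranone alpha carbon may be too weakly nucleophilic, or bromine may attack the iodine-bearing carbon (ipso halogen exchange) or oxidise the alcohol. The fallback sets out from 3, omits the electrophilic bromination and installs the halogen by directed metalation. Suzuki coupling of 3 with 6 (conditions of step 5) gives 4-[6-(hydroxymethyl)-3-(methoxymethoxy)-4-oxo-4H-pyran-2-yl]-2-methoxyphenyl 2,2-dimethylpropanoate F4. TEMPO/PhI(OAc)2 oxidation gives 6-[4-(2,2-dimethylpropanoyloxy)-3-methoxyphenyl]-5-(methoxymethoxy)-4-oxo-4H-pyran-2-carboxylic acid F5, and MeI/KHCO3 gives its methyl ester, methyl 6-[4-(2,2-dimethylpropanoyloxy)-3-methoxyphenyl]-5-(methoxymethoxy)-4-oxo-4H-pyran-2-carboxylate F6. Deprotonation of the single ring C–H, flanked by the ketone and the ester, with TMPMgCl·LiCl (THF, −40 °C) and an iodine quench should give methyl 6-[4-(2,2-dimethylpropanoyloxy)-3-methoxyphenyl]-3-iodo-5-(methoxymethoxy)-4-oxo-4H-pyran-2-carboxylate F7. Stille coupling of this iodide with 10 under the conditions of step 8 rejoins the route at 11.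

3. Step 13. Sulfation of the hindered, hydrogen-bonded O3 may stay incomplete, O5 may be partly sulfated under forcing, and material may be lost on purifying the polar salts. The fallback sets out from 19 and uses protected sulfate diesters. 2,2,2-Trichloroethyl chlorosulfate (2.2 equiv) with Et3N and DMAP in THF at 0 °C should give the neutral diester 2-methoxy-4-{5-hydroxy-4-oxo-3,7-bis[(2,2,2-trichloroethoxy)sulfonyloxy]-4H-chromen-2-yl}phenyl 2,2-dimethylpropanoate F8, which can be purified on silica and freed from regioisomers. Zn dust and HCO2NH4 in MeOH at rt then remove both trichloroethyl groups reductively, rejoining the route at 20.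

**Further compounds**

F1 | step 11 | methyl 2-{6-[4-(2,2-dimethylpropanoyloxy)-3-methoxyphenyl]-3-(1-ethoxyethenyl)-5-(methoxymethoxy)-4-oxo-4H-pyran-2-yl}acetate | COC(=O)Cc1oc(-c2ccc(OC(=O)C(C)(C)C)c(OC)c2)c(OCOC)c(=O)c1C(=C)OCC
F2 | step 11 | methyl 2-{3-acetyl-6-[4-(2,2-dimethylpropanoyloxy)-3-methoxyphenyl]-5-(methoxymethoxy)-4-oxo-4H-pyran-2-yl}acetate | COC(=O)Cc1oc(-c2ccc(OC(=O)C(C)(C)C)c(OC)c2)c(OCOC)c(=O)c1C(C)=O
F3 | step 11 | 4-[5,7-dihydroxy-3-(methoxymethoxy)-4-oxo-4H-chromen-2-yl]-2-methoxyphenyl 2,2-dimethylpropanoate | COCOc1c(-c2ccc(OC(=O)C(C)(C)C)c(OC)c2)oc2cc(O)cc(O)c2c1=O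
F4 | step 3 | 4-[6-(hydroxymethyl)-3-(methoxymethoxy)-4-oxo-4H-pyran-2-yl]-2-methoxyphenyl 2,2-dimethylpropanoate | O=c1cc(CO)oc(-c2ccc(OC(=O)C(C)(C)C)c(OC)c2)c1OCOC
F5 | step 3 | 6-[4-(2,2-dimethylpropanoyloxy)-3-methoxyphenyl]-5-(methoxymethoxy)-4-oxo-4H-pyran-2-carboxylic acid | O=C(O)c1cc(=O)c(OCOC)c(-c2ccc(OC(=O)C(C)(C)C)c(OC)c2)o1
F6 | step 3 | methyl 6-[4-(2,2-dimethylpropanoyloxy)-3-methoxyphenyl]-5-(methoxymethoxy)-4-oxo-4H-pyran-2-carboxylate | COC(=O)c1cc(=O)c(OCOC)c(-c2ccc(OC(=O)C(C)(C)C)c(OC)c2)o1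
F7 | step 3 | methyl 6-[4-(2,2-dimethylpropanoyloxy)-3-methoxyphenyl]-3-iodo-5-(methoxymethoxy)-4-oxo-4H-pyran-2-carboxylate | COC(=O)c1oc(-c2ccc(OC(=O)C(C)(C)C)c(OC)c2)c(OCOC)c(=O)c1I
F8 | step 13 | 2-methoxy-4-{5-hydroxy-4-oxo-3,7-bis[(2,2,2-trichloroethoxy)sulfonyloxy]-4H-chromen-2-yl}phenyl 2,2-dimethylpropanoate | COc1cc(-c2oc3cc(OS(=O)(=O)OCC(Cl)(Cl)Cl)cc(O)c3c(=O)c2OS(=O)(=O)OCC(Cl)(Cl)Cl)ccc1OC(=O)C(C)(C)C
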